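All constants stand for no real mixture; the result is computed.

Two exits compete. The open intermediate, formed reversibly from the substrate, either meets the second intermediate and gives target, or meets the capture agent and is trapped.

common to all: partner 14.4 mM; capture agent 16.0 mM

| charge | substrate | remark | time |
|---|---|---|---|
| Tuesday's | 16 mM | a single well-mixed tank run continuously and read at steady state, 10.0 h in it on average |  |
| Friday's | 16 mM | one stirred flow tank at steady state, fed with the mixture as stated, mean residence time 2.0 h |  |
| Sunday's | 16 mM | everything together in a closed stirred flask, run for 2.0 h | 2.0 h |
| Saturday's | 16 mM (fed, over 2.00 h) | all but substrate at the start; substrate goes in evenly over 2.00 h, the run ends at 2.0 h | 2.0 h |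

    partner → second intermediate (k1 = 0.938 /h)
    open intermediate + capture agent → trapped intermediate (k2 = 90.4 /M/h)
    substrate ⇌ open intermediate (K3 = 0.37, k3 = 0.802 /h)
    open intermediate + second intermediate → target (k4 = 71.8 /M/h)

- the stated concentrations are those of everything mixed, before any reaction; amounts are the same in each set-up
- the feed brings no volume worth counting
- run time (Sunday's): 2.0 h

1. the set-up with the highest amount of target at the outlet or at the end, in percent of the substrate put in ("none" if the first two lie within 2 percentage points) (Tuesday's / Friday's / Sunday's / Saturday's / none)
2. amount of target at the outlet or at the end, in percent of the substrate put in, Tuesday's
3. amount of target at the outlet or at the end, in percent of the substrate put in, Friday's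
4. amount of target at the outlet or at the end, in percent of the substrate put in, Sunday's
5. amount of target at the outlet or at the end, in percent of the substrate put in, Saturday's

Both exits are first order in the open intermediate, so it cancels from the ratio of their rates. The target exit leads once the second intermediate exceeds 1.26 times the capture agent. This crossing is the selectivity factor of the two exits. The charges stand at 0.900, below it.

My own measure is the par share: the part of the open intermediate leaving by the target exit when the second intermediate stands at the partner's full charge and the capture agent at its own, 41.7%. Where the second intermediate and the capture agent stand in that ratio, target should be roughly this share of what has turned over.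

Two colleagues dispute what matters. The first holds the clock view: turnover needs time. The partner's mean life is 1.07 h. Tuesday's tank gives 10.0 h on average, longer, and converts 90.4% of the partner.

The second holds the dosing view. Sunday's flask starts with no second intermediate, while the capture agent stands at its full charge. In Saturday's flask, the substrate arrives evenly. By 1.00 h, up to 8.76 mM of second intermediate has formed, and against the full capture charge that gives a share of 30.3%.

I side with the clock: Saturday's dose finishes at 2.00 h, and the run ends at 2.0 h. The forecast sides with it too, naming Tuesday's: 29.7% for Tuesday's, 11.2% for Friday's, 12.9% for Sunday's and 7.7% for Saturday's. Of Saturday's it says “there is too little time”.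

The simulation gives 29.8% for Tuesday's, the highest, against 11.2% for Friday's, 12.9% for Sunday's and 7.75% for Saturday's. The best set-up is Tuesday's, as the clock view said. The dosing view has its region in the long run: at 20.0 h, Saturday's flask holds 41.6% of target, more than the 39.5% in Sunday's. Tuesday's tank also delivers 42.1% as trapped intermediate, so 71.8% has left by the two exits. The par share of that is 29.9% of the substrate put in.

Now take Saturday's flask with 24 mM of partner. The ratio to the capture agent becomes 1.50, above the crossing, and the par share rises to 54.4%, a factor of 1.30. Computed at 2.00 h, that flask holds 11.8% of target and 14.1% trapped, a share of 45.6% against 33.6% in Saturday's own, a factor of 1.36.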